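**Retrosynthetic overview**
1. No ring is formed: both benzene rings are bought intact (2,6-dimethoxyphenol and 3,4,5-trimethoxybenzaldehyde).
2. C4'–allyl is installed last, by sterically controlled C–H borylation and Suzuki allylation of the des-allyl diol 12, so that no second alkene is present during alkene cleavage.
3. C9–OH comes from ozonolysis/NaBH4 of the vinyl group of homoallylic alcohol 10.
4. C7–C8 (key): an α-aryloxy carbanion (metalated allyl aryl ether, a reversed-polarity d1/homoenolate-type reagent) is used as the chiral (Z)-γ-aryloxyallyl-B(Ipc)2 and added to aldehyde 5, setting both stereocentres at once.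
5. Allyl aryl ether 3 comes from phenol 1 and allyl bromide 2.

Assumption: the target is the (7R,8R)-threo isomer as drawn; the reagent-controlled ee of step 2 (typically about 90 % or better for this reaction class) is raised to a single enantiomer by recrystallisation of diol 12.

**Route**

Step 1
Reactants: 1 2,6-dimethoxyphenol; 2 allyl bromide
Product: 3 2-(allyloxy)-1,3-dimethoxybenzene
Conditions: K2CO3, acetone, reflux
Reagents that add atoms: none
Why: Williamson ether synthesis (SN2 O-allylation of the phenoxide), run far below the temperature at which the aryl allyl ether would undergo Claisen rearrangement.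

Step 2
Reactants: 3 2-(allyloxy)-1,3-dimethoxybenzene; 4 (−)-B-methoxydiisopinocampheylborane (from (+)-α-pinene); 5 3,4,5-trimethoxybenzaldehyde
Product: 10 (1R,2R)-2-(2,6-dimethoxyphenoxy)-1-(3,4,5-trimethoxyphenyl)but-3-en-1-ol, via oxyallyllithium 6 (not isolated), via methoxyborate complex 7 (not isolated), via Z-allylborane 8 (not isolated), via borinate ester 9 (not isolated)
Conditions: s-BuLi, THF, −78 °C; 4, −78 °C; BF3·OEt2, −78 °C; 5, −78 °C, 4 h; then NaOH, H2O2, 0 °C to rt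
Reagents that add atoms: none
Why: Kinetic α-deprotonation of the allyl aryl ether gives the O→Li-chelated (Z)-oxyallyl anion (an α-oxygenated carbanion, so the ether carbon reacts with reversed polarity), boron is delivered to the γ-terminus, and the (Z)-γ-aryloxyallylborane adds to 5 through a closed chair transition state (Brown asymmetric γ-alkoxyallylboration) in which the Z-aryloxy group is axial and the aryl of 5 equatorial, giving the syn (threo) relationship, while the isopinocampheyl groups derived from (+)-α-pinene direct attack to the Si face of the aldehyde, so that C1 (R) and C2 (R) are both set in the C–C bond-forming event.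

Step 3
Reactants: 10 (1R,2R)-2-(2,6-dimethoxyphenoxy)-1-(3,4,5-trimethoxyphenyl)but-3-en-1-ol
Product: 12 (1R,2R)-2-(2,6-dimethoxyphenoxy)-1-(3,4,5-trimethoxyphenyl)propane-1,3-diol, via aldehyde 11 (not isolated)
Conditions: O3, CH2Cl2–MeOH 4:1, NaHCO3, −78 °C (Sudan III end point); then NaBH4, −78 to 0 °C
Reagents that add atoms: ozone, [O-][O+]=O
Why: Ozonolysis with reductive (NaBH4) work-up cleaves the only C=C and reduces aldehyde 11 in the flask before its α-aryloxy centre can epimerise; no stereocentre is formed or touched, and the descriptor at C2 stays R because C1 still outranks CH2OH.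

Step 4
Reactants: 12 (1R,2R)-2-(2,6-dimethoxyphenoxy)-1-(3,4,5-trimethoxyphenyl)propane-1,3-diol; 13 bis(pinacolato)diboron; 2 allyl bromide
Product: 16 (1R,2R)-2-(4-allyl-2,6-dimethoxyphenoxy)-1-(3,4,5-trimethoxyphenyl)propane-1,3-diol, via bis(boryl) ether 14 (not isolated), via arylboronate 15 (not isolated)
Conditions: 13 (2.2 equiv), [Ir(OMe)(cod)]2 (2.5 mol %), 3,4,7,8-Me4-phen (5 mol %), THF, 80 °C; evaporate; then 2 (3 equiv), Pd(dppf)Cl2 (5 mol %), aq K3PO4, THF, 45 °C
Reagents that add atoms: none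
Why: Iridium-catalysed C–H borylation (Hartwig–Miyaura type) is sterically controlled and, once the two OH groups are capped in the flask as O–Bpin, the only aryl C–H not ortho to a substituent is C4 of the dimethoxyphenoxy ring, whose boronate then undergoes Suzuki–Miyaura allyl–aryl coupling under aqueous phosphate, which also hydrolyses the O–B bonds; no stereocentre is involved.

**Compound list**
1 | 2,6-dimethoxyphenol | COc1cccc(OC)c1O | starting material
2 | allyl bromide (3-bromoprop-1-ene) | C=CCBr | starting material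
3 | 2-(allyloxy)-1,3-dimethoxybenzene | C=CCOc1c(OC)cccc1OC | intermediate
4 | (−)-B-methoxydiisopinocampheylborane, from (+)-α-pinene | COB([C@@H]1C[C@@H]2C[C@H]([C@H]1C)C2(C)C)[C@@H]1C[C@@H]2C[C@H]([C@H]1C)C2(C)C | starting material
5 | 3,4,5-trimethoxybenzaldehyde | COc1cc(C=O)cc(OC)c1OC | starting material
6 | [(Z)-3-(2,6-dimethoxyphenoxy)allyl]lithium | [Li]C/C=C\Oc1c(OC)cccc1OC | intermediate
7 | lithium [(Z)-3-(2,6-dimethoxyphenoxy)allyl](methoxy)diisopinocampheylborate | [Li+].CO[B-](C/C=C\Oc1c(OC)cccc1OC)([C@@H]1C[C@@H]2C[C@H]([C@H]1C)C2(C)C)[C@@H]1C[C@@H]2C[C@H]([C@H]1C)C2(C)C | intermediate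
8 | [(Z)-3-(2,6-dimethoxyphenoxy)allyl]diisopinocampheylborane | COc1cccc(OC)c1O/C=C\CB([C@@H]1C[C@@H]2C[C@H]([C@H]1C)C2(C)C)[C@@H]1C[C@@H]2C[C@H]([C@H]1C)C2(C)C | intermediate
9 | diisopinocampheylborinate ester of 10 (O-B(Ipc)2 on the C1 oxygen) | COc1cccc(OC)c1O[C@H](C=C)[C@H](OB([C@@H]1C[C@@H]2C[C@H]([C@H]1C)C2(C)C)[C@@H]1C[C@@H]2C[C@H]([C@H]1C)C2(C)C)c1cc(OC)c(OC)c(OC)c1 | intermediate
10 | (1R,2R)-2-(2,6-dimethoxyphenoxy)-1-(3,4,5-trimethoxyphenyl)but-3-en-1-ol | COc1cccc(OC)c1O[C@H](C=C)[C@H](O)c1cc(OC)c(OC)c(OC)c1 | intermediate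
11 | (2S,3R)-2-(2,6-dimethoxyphenoxy)-3-hydroxy-3-(3,4,5-trimethoxyphenyl)propanal | COc1cccc(OC)c1O[C@H](C=O)[C@H](O)c1cc(OC)c(OC)c(OC)c1 | intermediate
12 | (1R,2R)-2-(2,6-dimethoxyphenoxy)-1-(3,4,5-trimethoxyphenyl)propane-1,3-diol | COc1cccc(OC)c1O[C@H](CO)[C@H](O)c1cc(OC)c(OC)c(OC)c1 | intermediate
13 | bis(pinacolato)diboron | CC1(C)OB(OC1(C)C)B1OC(C)(C)C(C)(C)O1 | starting material
14 | 1,3-bis(O-pinacolboryl) ether of 12 | COc1cccc(OC)c1O[C@H](COB1OC(C)(C)C(C)(C)O1)[C@H](OB1OC(C)(C)C(C)(C)O1)c1cc(OC)c(OC)c(OC)c1 | intermediate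
15 | 1,3-bis(O-pinacolboryl) ether of 12 carrying Bpin at C4 of the dimethoxyphenoxy ring | COc1cc(B2OC(C)(C)C(C)(C)O2)cc(OC)c1O[C@H](COB1OC(C)(C)C(C)(C)O1)[C@H](OB1OC(C)(C)C(C)(C)O1)c1cc(OC)c(OC)c(OC)c1 | intermediate
16 | (1R,2R)-2-(4-allyl-2,6-dimethoxyphenoxy)-1-(3,4,5-trimethoxyphenyl)propane-1,3-diol (CNP0308568.1) | C=CCc1cc(OC)c(O[C@H](CO)[C@H](O)c2cc(OC)c(OC)c(OC)c2)c(OC)c1 | target

**Totals and risks**

Total step count: 4. Longest linear sequence: 4 steps (1 → 3 → 10 → 12 → 16).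

Steps most likely to fail:

Step 2 (key aryloxyallylboration). The hindered 2,6-dimethoxyphenyl allyl ether has not been used in this reaction; ring lithiation next to OMe, loss of Z-geometry or reduced ee are possible. Fallback, setting out from 1 and coming back at 8: phenol 1 is O-propargylated (propargyl bromide, K2CO3, acetone) to 1,3-dimethoxy-2-(prop-2-yn-1-yloxy)benzene F1. Catalytic KOtBu in THF isomerises this to the aryloxyallene 1,3-dimethoxy-2-(propa-1,2-dien-1-yloxy)benzene F2. Hydroboration of F2 with (−)-diisopinocampheylborane (from (+)-α-pinene) at −78 to −40 °C adds B–H across the terminal C=C from the face anti to the aryloxy group. This gives the same (Z)-allylborane 8 without any organolithium, and 5 is then added as in step 2.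

Step 4 (one-pot C–H borylation/allylation). The two OH groups consume boron reagent, the electron-rich ring borylates slowly, and the allyl–aryl coupling may suffer protodeboronation or allyl-to-propenyl isomerisation. Fallback, setting out from aldehyde 5 with a pre-halogenated phenol and coming back at 16:
- Commercial 4-bromo-2,6-dimethoxyphenol F4 is O-propargylated to 5-bromo-1,3-dimethoxy-2-(prop-2-yn-1-yloxy)benzene F5 and isomerised (cat. KOtBu) to 5-bromo-1,3-dimethoxy-2-(propa-1,2-dien-1-yloxy)benzene F6.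
- Hydroboration with (−)-diisopinocampheylborane gives [(Z)-3-(4-bromo-2,6-dimethoxyphenoxy)allyl]diisopinocampheylborane F7, which tolerates the aryl bromide.
- Addition to 5 gives the borinate ester of the adduct F8, and NaOH/H2O2 releases (1R,2R)-2-(4-bromo-2,6-dimethoxyphenoxy)-1-(3,4,5-trimethoxyphenyl)but-3-en-1-ol F9.
- Ozonolysis proceeds through (2S,3R)-2-(4-bromo-2,6-dimethoxyphenoxy)-3-hydroxy-3-(3,4,5-trimethoxyphenyl)propanal F10, and NaBH4 gives (1R,2R)-2-(4-bromo-2,6-dimethoxyphenoxy)-1-(3,4,5-trimethoxyphenyl)propane-1,3-diol F11.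
- Stille coupling of F11 with allyltributylstannane (Pd(PPh3)4, CsF, dioxane, 90 °C) gives 16.

Step 3 (ozonolysis). Ozone may attack the polyalkoxy arenes, and aldehyde 11 may epimerise or undergo retro-aldol cleavage. Fallback, setting out from 10 and coming back at 11: catalytic OsO4 with NMO (acetone–water) dihydroxylates the vinyl group to 2-(2,6-dimethoxyphenoxy)-1-(3,4,5-trimethoxyphenyl)butane-1,3,4-triol F3 (C1 and C2 as in 10, C3 as an epimer mixture). NaIO4 in buffered THF–water at 0 °C cleaves the terminal diol to aldehyde 11, which is reduced at once with NaBH4 to 12.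

Further compounds
F1 | step 2 | 1,3-dimethoxy-2-(prop-2-yn-1-yloxy)benzene | C#CCOc1c(OC)cccc1OC
F2 | step 2 | 1,3-dimethoxy-2-(propa-1,2-dien-1-yloxy)benzene | C=C=COc1c(OC)cccc1OC
F3 | step 3 | 2-(2,6-dimethoxyphenoxy)-1-(3,4,5-trimethoxyphenyl)butane-1,3,4-triol (C1, C2 as in 10; C3 epimer mixture) | COc1cccc(OC)c1O[C@H](C(O)CO)[C@H](O)c1cc(OC)c(OC)c(OC)c1
F4 | step 4 | 4-bromo-2,6-dimethoxyphenol | COc1cc(Br)cc(OC)c1O
F5 | step 4 | 5-bromo-1,3-dimethoxy-2-(prop-2-yn-1-yloxy)benzene | C#CCOc1c(OC)cc(Br)cc1OC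
F6 | step 4 | 5-bromo-1,3-dimethoxy-2-(propa-1,2-dien-1-yloxy)benzene | C=C=COc1c(OC)cc(Br)cc1OC
F7 | step 4 | [(Z)-3-(4-bromo-2,6-dimethoxyphenoxy)allyl]diisopinocampheylborane | COc1cc(Br)cc(OC)c1O/C=C\CB([C@@H]1C[C@@H]2C[C@H]([C@H]1C)C2(C)C)[C@@H]1C[C@@H]2C[C@H]([C@H]1C)C2(C)C
F8 | step 4 | diisopinocampheylborinate ester of F9 | COc1cc(Br)cc(OC)c1O[C@H](C=C)[C@H](OB([C@@H]1C[C@@H]2C[C@H]([C@H]1C)C2(C)C)[C@@H]1C[C@@H]2C[C@H]([C@H]1C)C2(C)C)c1cc(OC)c(OC)c(OC)c1
F9 | step 4 | (1R,2R)-2-(4-bromo-2,6-dimethoxyphenoxy)-1-(3,4,5-trimethoxyphenyl)but-3-en-1-ol | COc1cc(Br)cc(OC)c1O[C@H](C=C)[C@H](O)c1cc(OC)c(OC)c(OC)c1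
F10 | step 4 | (2S,3R)-2-(4-bromo-2,6-dimethoxyphenoxy)-3-hydroxy-3-(3,4,5-trimethoxyphenyl)propanal | COc1cc(Br)cc(OC)c1O[C@H](C=O)[C@H](O)c1cc(OC)c(OC)c(OC)c1
F11 | step 4 | (1R,2R)-2-(4-bromo-2,6-dimethoxyphenoxy)-1-(3,4,5-trimethoxyphenyl)propane-1,3-diol | COc1cc(Br)cc(OC)c1O[C@H](CO)[C@H](O)c1cc(OC)c(OC)c(OC)c1
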